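**Retrosynthetic overview**
- The strategy rests on C8, the CH(CH3) carbon joined to ring A (the eugenol-derived 5-allyl-2-hydroxy-3-methoxyphenyl ring) and to the carbinol carbon C7 that carries ring B (3,4-dimethoxyphenyl). In the C7 ketone, C8–H is benzylic and α to an aryl ketone, so it is configurationally labile, and the (7S,8S) pair is the Felkin–Anh outcome of reducing that ketone.
- Disconnections, last to first: phenol O–Si (fluoride); C7–H (asymmetric hydrogenation of the racemic ketone with dynamic kinetic resolution, setting both stereocentres); C8–C(ring A) (palladium-catalysed enolate arylation); ring A C–Br (bromination of eugenol).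
- No ring is formed at any stage: rings A and B are bought intact as eugenol and 3,4-dimethoxypropiophenone.

Key step: step 5

Remark on the chemistry: C7 is the carbinol carbon and C8 the methyl-bearing carbon; the (R)-diphosphine/(R)-diamine catalyst antipode is assumed to give the 7S carbinol by analogy with simple aryl alkyl ketones, to be checked on a small scale and replaced by the (S)/(S) antipode if the sense is opposite.

Step 1
Reactants: 1 eugenol (4-allyl-2-methoxyphenol)
Product: 2 2-bromo-4-(2,3-dibromopropyl)-6-methoxyphenol (racemic at the CHBr carbon)
Conditions: Br2 (2.1 equiv), CH2Cl2, 0 °C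
Reagents that add atoms: bromine, BrBr
Why: Electrophilic aromatic bromination of the activated phenol should go ortho to the OH (the para position is blocked by the side chain), while the second equivalent of Br2 adds across the allyl alkene, so the alkene is deliberately taken through to its dibromide instead of reacting unselectively.

Step 2
Reactants: 2 2-bromo-4-(2,3-dibromopropyl)-6-methoxyphenol
Product: 3 6-bromoeugenol (4-allyl-2-bromo-6-methoxyphenol)
Conditions: Zn dust (3 equiv), AcOH/EtOH, 0 to 25 °C
Reagents that add atoms: none
Why: Zinc-mediated reductive 1,2-elimination of the vicinal dibromide should restore the terminal alkene, and the aryl C–Br bond is not reduced by zinc under these mild conditions.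

Step 3
Reactants: 3 6-bromoeugenol; 4 chlorotriisopropylsilane
Product: 5 (4-allyl-2-bromo-6-methoxyphenoxy)triisopropylsilane
Conditions: imidazole (2.5 equiv), DMAP (cat.), DMF, 25 to 40 °C
Reagents that add atoms: chlorotriisopropylsilane 4, CC(C)[Si](Cl)(C(C)C)C(C)C
Why: Imidazole-promoted O-silylation of the phenol (silyl ether formation); the bulky triisopropylsilyl group is chosen because it should survive K3PO4 and catalytic alkoxide, keeps the phenol from closing onto the later ketone, and comes off with fluoride without acid.

Step 4
Reactants: 5 (4-allyl-2-bromo-6-methoxyphenoxy)triisopropylsilane; 6 1-(3,4-dimethoxyphenyl)propan-1-one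
Product: 7 racemic 1-(3,4-dimethoxyphenyl)-2-[5-allyl-3-methoxy-2-(triisopropylsilyloxy)phenyl]propan-1-one
Conditions: Pd(OAc)2 (3 mol%), 2-dicyclohexylphosphino-2'-methylbiphenyl (6 mol%), K3PO4 (2.5 equiv), toluene, 80–90 °C
Reagents that add atoms: none
Why: Buchwald–Hartwig-type palladium-catalysed α-arylation of a ketone enolate, in which oxidative addition of the aryl bromide to zerovalent palladium, enolate binding and C–C reductive elimination (helped by the bulky electron-rich phosphine) form the C8–ring A bond; the tertiary α-carbon of the product should not arylate again, and C8 is formed as the racemate on purpose.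

Step 5
Reactants: 7 racemic 1-(3,4-dimethoxyphenyl)-2-[5-allyl-3-methoxy-2-(triisopropylsilyloxy)phenyl]propan-1-one
Product: 9 (1S,2S)-1-(3,4-dimethoxyphenyl)-2-[5-allyl-3-methoxy-2-(triisopropylsilyloxy)phenyl]propan-1-ol, via potassium enolate 8 (not isolated)
Conditions: RuCl2[(R)-xylbinap][(R)-daipen] (1 mol%), t-BuOK (10 mol%), H2 (10 atm), degassed i-PrOH, 25 °C
Reagents that add atoms: none
Why: Noyori-type asymmetric hydrogenation run as a dynamic kinetic resolution: t-BuOK converts the dichloride into the 18-electron RuH2(diphosphine)(diamine) species, which passes a hydride from Ru and a proton from N–H to the C7 carbonyl in an outer-sphere six-membered transition state, while the same base keeps the two enantiomers of 7 in rapid exchange through the achiral potassium enolate 8. The closest known reaction type is the diphosphine/diamine–ruthenium hydrogenation of racemic α-aryl ketones (2-arylcycloalkanones and acyclic α-branched aryl ketones) in alkoxide/i-PrOH. No ring is closed. C7 is set by the catalyst, whose (R)/(R) antipode should add hydride to the carbonyl face that gives the 7S carbinol, and C8 is set by the resolution, because only in the (8S) ketone does that face coincide with the Felkin–Anh trajectory (hydride anti to the bulky ortho-silyloxyaryl group and past H, not CH3), so this enantiomer should be drained while the (8R) ketone is returned through 8. The step needs carbonyl-face enantioselectivity, anti diastereoselectivity (anti referring to OH and CH3 on the ring A–C8–C7–ring B zigzag) and C=O over C=C chemoselectivity, secured in turn by the catalyst chirality, by the size gap between aryl and methyl at C8 combined with the acidity of the doubly activated C8–H, and by the outer-sphere mechanism, which offers the allyl alkene no coordination site. The alcohol formed has no acidic C8–H, so the (7S,8S) pair should be configurationally stable once made.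

Step 6
Reactants: 9 (1S,2S)-1-(3,4-dimethoxyphenyl)-2-[5-allyl-3-methoxy-2-(triisopropylsilyloxy)phenyl]propan-1-ol
Product: 10 (1S,2S)-1-(3,4-dimethoxyphenyl)-2-[2-hydroxy-3-methoxy-5-(prop-2-en-1-yl)phenyl]propan-1-ol (target CNP0176583.1)
Conditions: Bu4NF (1.2 equiv), AcOH (1.2 equiv), THF, 0 °C; pH 7 buffer work-up, chromatography on Et3N-deactivated silica
Reagents that add atoms: none
Why: Fluoride-induced Si–O cleavage (silyl ether deprotection) driven by the strong Si–F bond; the acetic acid buffer should prevent both base-induced allyl migration and acid-induced closure of the phenol onto the benzylic C7 (dihydrobenzofuran formation), and neither stereocentre is touched.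

**Compound list**
1 | eugenol (4-allyl-2-methoxyphenol) | C=CCc1ccc(O)c(OC)c1 | starting material
2 | 2-bromo-4-(2,3-dibromopropyl)-6-methoxyphenol, racemic at CHBr | BrCC(Br)Cc1cc(Br)c(O)c(OC)c1 | intermediate
3 | 6-bromoeugenol (4-allyl-2-bromo-6-methoxyphenol) | C=CCc1cc(Br)c(O)c(OC)c1 | intermediate
4 | chlorotriisopropylsilane | CC(C)[Si](Cl)(C(C)C)C(C)C | starting material
5 | (4-allyl-2-bromo-6-methoxyphenoxy)triisopropylsilane | C=CCc1cc(Br)c(O[Si](C(C)C)(C(C)C)C(C)C)c(OC)c1 | intermediate
6 | 1-(3,4-dimethoxyphenyl)propan-1-one | CCC(=O)c1ccc(OC)c(OC)c1 | starting material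
7 | racemic 1-(3,4-dimethoxyphenyl)-2-[5-allyl-3-methoxy-2-(triisopropylsilyloxy)phenyl]propan-1-one | C=CCc1cc(OC)c(O[Si](C(C)C)(C(C)C)C(C)C)c(C(C)C(=O)c2ccc(OC)c(OC)c2)c1 | intermediate
8 | potassium enolate of ketone 7 (enolate geometry not defined) | C=CCc1cc(OC)c(O[Si](C(C)C)(C(C)C)C(C)C)c(C(C)=C([O-])c2ccc(OC)c(OC)c2)c1.[K+] | intermediate
9 | (1S,2S)-1-(3,4-dimethoxyphenyl)-2-[5-allyl-3-methoxy-2-(triisopropylsilyloxy)phenyl]propan-1-ol | C=CCc1cc(OC)c(O[Si](C(C)C)(C(C)C)C(C)C)c([C@H](C)[C@H](O)c2ccc(OC)c(OC)c2)c1 | intermediate
10 | (1S,2S)-1-(3,4-dimethoxyphenyl)-2-[2-hydroxy-3-methoxy-5-(prop-2-en-1-yl)phenyl]propan-1-ol | C=CCc1cc(OC)c(O)c([C@H](C)[C@H](O)c2ccc(OC)c(OC)c2)c1 | target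

**Total step count:** 6. **Longest linear sequence:** 6 steps (1 → 2 → 3 → 5 → 7 → 9 → 10).

**Steps most likely to fail**

Step 5. Enolisation at the crowded C8–H may be slower than hydrogenation, so the resolution stops being dynamic. The ortho-silyloxy group may also erode the facial preference of the catalyst, the hindered ketone may reduce slowly, and alkoxide may shift or strip the silyl group (step 6 would clear a silyl group that had moved to the C7 oxygen). The fallback sets out from 7 and returns at 9. Substrate-controlled Felkin–Anh reduction of racemic 7 with LiBH(s-Bu)3 in THF at −78 °C should give the racemic anti alcohol F1. Preparative chromatography of F1 on a chiral stationary phase then supplies 9. The unwanted (1R,2R) enantiomer F2 is oxidised with Dess–Martin periodinane back to the ketone, which racemises on brief exposure to base and re-enters as 7.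

Step 4. Oxidative addition and reductive elimination at the crowded, electron-rich ortho-silyloxy aryl bromide may be slow. Heck-type insertion or palladium hydride migration of the allyl alkene, hydrodebromination or base-induced desilylation could then compete. The fallback reverses the polarity; it sets out from 5 and 6 and returns at 7. Magnesium insertion into 5 (Mg turnings, LiCl, THF) gives the arylmagnesium bromide F3, which ZnBr2 converts into the arylzinc bromide F4. α-Bromination of 6 with CuBr2 (EtOAc/CHCl3, reflux) gives racemic 2-bromo-1-(3,4-dimethoxyphenyl)propan-1-one F5. Nickel-catalysed Negishi coupling of F4 with F5 (NiCl2(dme), a pybox ligand, DME/THF, −30 °C) is a known stereoconvergent α-arylation of racemic α-bromo ketones that needs neither strong base nor heat, and should give 7. The enantiomeric composition of 7 is irrelevant because step 5 equilibrates C8.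

Step 1. The very electron-rich ring may over-brominate, or substitute para to the methoxy group instead of ortho to the hydroxyl, once excess Br2 and HBr are present. The fallback sets out from 1 and returns at 3, bypassing 2 and step 2. It is a direct ortho-selective monobromination of the phenol with N-bromosuccinimide and catalytic i-Pr2NH in CH2Cl2 at 0 °C, a known amine-mediated ortho-bromination in which the N-bromoamine is delivered by hydrogen bonding to the OH. The isolated alkene should be left untouched at low temperature, and no new compound is made.

**Further compounds**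
F1 | step 5 | racemic anti alcohol silyl ether (1:1 mixture of 9 and its enantiomer) | C=CCc1cc(OC)c(O[Si](C(C)C)(C(C)C)C(C)C)c([C@H](C)[C@H](O)c2ccc(OC)c(OC)c2)c1.C=CCc1cc(OC)c(O[Si](C(C)C)(C(C)C)C(C)C)c([C@@H](C)[C@@H](O)c2ccc(OC)c(OC)c2)c1
F2 | step 5 | (1R,2R)-1-(3,4-dimethoxyphenyl)-2-[5-allyl-3-methoxy-2-(triisopropylsilyloxy)phenyl]propan-1-ol | C=CCc1cc(OC)c(O[Si](C(C)C)(C(C)C)C(C)C)c([C@@H](C)[C@@H](O)c2ccc(OC)c(OC)c2)c1
F3 | step 4 | [5-allyl-3-methoxy-2-(triisopropylsilyloxy)phenyl]magnesium bromide | C=CCc1cc([Mg]Br)c(O[Si](C(C)C)(C(C)C)C(C)C)c(OC)c1
F4 | step 4 | [5-allyl-3-methoxy-2-(triisopropylsilyloxy)phenyl]zinc bromide | C=CCc1cc([Zn]Br)c(O[Si](C(C)C)(C(C)C)C(C)C)c(OC)c1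
F5 | step 4 | racemic 2-bromo-1-(3,4-dimethoxyphenyl)propan-1-one | CC(Br)C(=O)c1ccc(OC)c(OC)c1
F0 | step 1 | none | none
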